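Guaiane numbering is used throughout: C1/C5 ring fusion, C4 and C10 methyl carbinols, C6 secondary carbinol, C7 side-chain carbon. The seven-membered ring is cut at C5–C6 and C1–C10. Its five-carbon unit C6–C10 is oxygenated at both ends, so it is brought in as 3-oxidopyrylium, whose ring oxygen ties C6 to C10, and added across the C1=C5 bond of (R)-4-silyloxycyclopentenone in one intermolecular (5+2) cycloaddition. The silyloxy group sets the absolute sense of the cis ring fusion. The temporary oxygen bridge is then opened by Kishner eliminative reduction, and both methyl carbinols are raised two-directionally from exocyclic methylenes on the convex face.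

Key step: step 3

Remark on the chemistry: α is the face of the bicycle that carries H1 and H5. The exo/endo ratio of the cycloaddition is left open on purpose, because both bridgehead centres are erased later (C6 in step 5, C10 in step 7). Compounds 6–8 are therefore written without configuration at C6/C10, and 9–10 without configuration at C10. Compounds 1, 4 and 15 are taken as commercial.

Step 1
Reactants: 1 furan-2-ylmethanol
Product: 2 6-hydroxy-2H-pyran-3(6H)-one (racemic lactol)
Conditions: mCPBA, CH2Cl2, 0 °C
Reagents that add atoms: 3-chloroperbenzoic acid, OOC(=O)c1cccc(Cl)c1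
Why: Achmatowicz rearrangement, in which the peracid oxidises the furan, the ring opens to the ene-dione and the primary hydroxyl recloses to the pyranone lactol; its single stereocentre is lost in step 3.

Step 2
Reactants: 2 6-hydroxy-2H-pyran-3(6H)-one
Product: 3 6-acetoxy-2H-pyran-3(6H)-one (racemic)
Conditions: Ac2O, pyridine, DMAP (cat.), CH2Cl2, 0 °C
Reagents that add atoms: acetic anhydride, CC(=O)OC(C)=O
Why: Acylation of the anomeric hydroxyl installs the leaving group needed to form the ylide.

Step 3
Reactants: 3 6-acetoxy-2H-pyran-3(6H)-one; 4 (R)-4-(tert-butyldimethylsilyloxy)cyclopent-2-en-1-one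
Product: 6 oxa-bridged tricyclic enedione (exo/endo mixture at C6/C10), via 3-oxidopyrylium 5 (not isolated)
Conditions: 3 (3 equiv, slow addition), iPr2NEt, MeCN, 60 °C
Reagents that add atoms: none
Why: Base-induced loss of acetate from 3 gives 3-oxidopyrylium 5, which adds as a five-carbon dipole across the C1=C5 bond of 4 in a concerted, asynchronous thermal (5+2) cycloaddition, the known oxidopyrylium–alkene cycloaddition of electron-poor alkenes. The seven-membered carbocycle C1–C5–C6–C7–C8–C9–C10 is closed by this intermolecular cycloaddition through the new bonds C5–C6 and C1–C10, the pyrylium oxygen remaining as a temporary C6–O–C10 bridge. The cis ring fusion (C1, C5) follows from suprafacial addition to the cis alkene, and its absolute sense from approach of the dipole anti to the C4 silyloxy group. The bridgehead centres C6 and C10 may form as an exo/endo mixture, which is immaterial because C6 becomes sp2 in step 5 and C10 in step 7. The step needs regioselectivity, secured by bonding of the nucleophilic ylide carbon next to the oxido group (C6) to the electrophilic enone β-carbon (C5), the sense established for acrylates and vinyl ketones. Dimerisation of 5 is reversible on heating, so the ylide precursor is fed slowly and in excess.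

Step 4
Reactants: 6 oxa-bridged tricyclic enedione
Product: 7 oxa-bridged tricyclic diketone (C8–C9 saturated)
Conditions: H2 (1 atm), Pd/C, EtOAc, 25 °C
Reagents that add atoms: none
Why: Heterogeneous hydrogenation saturates the conjugated C8=C9 bond without touching ketones, silyl ether or ether bridge, forms no stereocentre, and removes the enone that would otherwise add hydrazine in step 5.

Step 5
Reactants: 7 oxa-bridged tricyclic diketone
Product: 9 4α-(tert-butyldimethylsilyloxy)-cis-bicyclo[5.3.0]dec-6-en-10-ol (both C10 epimers), via bis-hydrazone 8 (not isolated)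
Conditions: N2H4·H2O, AcOH (cat.), EtOH, 25–50 °C; evaporate; KOtBu, DMSO, 25 °C
Reagents that add atoms: none
Why: Kishner eliminative reduction: the anion of the C7 hydrazone expels the α-oxygen at C6, opening the bridge to the cis C6=C7 alkene and the C10 alkoxide with loss of N2, while the cyclopentanone hydrazone undergoes ordinary Wolff–Kishner reduction (room-temperature KOtBu/DMSO variant) to C2H2; forming the hydrazones first under buffered conditions avoids β-elimination of the silyloxy group, and C1, C4 and C5 are untouched.

Step 6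
Reactants: 9 silyl ether alkenol
Product: 10 cis-bicyclo[5.3.0]dec-6-ene-4α,10-diol (both C10 epimers)
Conditions: TBAF, THF, 25 °C
Reagents that add atoms: none
Why: Fluoride cleaves the secondary silyl ether through Si–F bond formation without affecting the alkene or the carbinols.

Step 7
Reactants: 10 alkene diol
Product: 11 cis-bicyclo[5.3.0]dec-6-ene-4,10-dione (H1, H5 α)
Conditions: Pr4N[RuO4] (cat.), N-methylmorpholine N-oxide, 4 Å molecular sieves, CH2Cl2, 25 °C
Reagents that add atoms: none
Why: Ley–Griffith oxidation converts both secondary alcohols to ketones under neutral, non-enolising conditions, so the β,γ-unsaturated C4 ketone does not move into conjugation, C1/C5 are not epimerised, and the C10 epimers converge to one compound.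

Step 8
Reactants: 11 alkene diketone
Product: 12 4,10-dimethylidene-cis-bicyclo[5.3.0]dec-6-ene
Conditions: Cp2TiMe2 (4 equiv), toluene, 65 °C, dark
Reagents that add atoms: dimethyltitanocene, C[Ti+2]C.c1cc[cH-]c1.c1cc[cH-]c1
Why: Petasis methylenation, in which thermally formed Cp2Ti=CH2 olefinates both ketones through oxatitanacyclobutanes without base, so the enolisable, epimerisable diketone is methylenated at both ends in one operation.

Step 9
Reactants: 12 triene
Product: 13 4β,10β-dimethyl-cis-bicyclo[5.3.0]dec-6-ene-4α,10α-diol
Conditions: Co(acac)2 (cat.), PhSiH3, O2 (1 atm), THF, 25 °C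
Reagents that add atoms: dioxygen, O=O
Why: Mukaiyama hydration: hydrogen-atom transfer to the two 1,1-disubstituted alkenes (much faster than to the cis-disubstituted C6=C7 bond) gives tertiary radicals at C4 and C10 that should be trapped by O2 on the convex α face, anti to the neighbouring ring bond at C5 and C1, setting both carbinols with OH α and methyl β.

Step 10
Reactants: 13 alkene diol
Product: 14 6α,7α-epoxy-4β,10β-dimethyl-cis-bicyclo[5.3.0]decane-4α,10α-diol
Conditions: VO(acac)2 (cat.), tBuOOH, CH2Cl2, 0 to 25 °C
Reagents that add atoms: tert-butyl hydroperoxide, CC(C)(C)OO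
Why: Hydroxyl-directed vanadium-catalysed epoxidation, in which the homoallylic C4 hydroxyl (supported by the C10 hydroxyl, both α) delivers the peroxide oxygen to the α face of C6=C7.

Step 11
Reactants: 15 2-bromoprop-2-en-1-ol
Product: 16 (2-bromoallyloxy)(tert-butyl)dimethylsilane
Conditions: TBSCl, imidazole, CH2Cl2, 25 °C
Reagents that add atoms: tert-butyldimethylsilyl chloride, CC(C)(C)[Si](C)(C)Cl
Why: Standard silylation of the primary alcohol masks the hydroxyl for the organolithium chemistry.

Step 12
Reactants: 14 epoxy diol; 16 bromoalkene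
Product: 18 ring-opened triol silyl ether, via alkenyllithium 17 (not isolated)
Conditions: 16 (6 equiv), tBuLi (12 equiv), Et2O, −78 °C; then 14, BF3·OEt2, THF, −78 °C
Reagents that add atoms: none
Why: Bromine–lithium exchange gives alkenyllithium 17, which opens the BF3-activated epoxide (organolithium/BF3 epoxide opening) by backside attack at C7, the carbon remote from the ring fusion and not shielded by the β-methyl at C4, so the side chain enters β and the C6 oxygen stays α; two equivalents of 17 are spent on the tertiary hydroxyls, which cannot open the epoxide themselves because they lie on its own face.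

Step 13
Reactants: 18 ring-opened triol silyl ether
Product: 19 7β-(3-hydroxyprop-1-en-2-yl)-4β,10β-dimethyl-cis-bicyclo[5.3.0]decane-4α,6α,10α-triol
Conditions: TBAF, THF, 25 °C
Reagents that add atoms: none
Why: Fluoride-mediated cleavage of the primary silyl ether frees the allylic alcohol.

Step 14
Reactants: 19 allylic alcohol triol
Product: 20 2-(4α,6α,10α-trihydroxy-4β,10β-dimethyl-cis-bicyclo[5.3.0]decan-7β-yl)propane-1,2,3-triol
Conditions: OsO4 (cat.), N-methylmorpholine N-oxide, acetone/H2O, 25 °C
Reagents that add atoms: N-methylmorpholine N-oxide, C[N+]1([O-])CCOCC1; water, O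
Why: Upjohn dihydroxylation of the only remaining alkene gives the side-chain triol, whose central carbon (C11) is not stereogenic because it carries two hydroxymethyl groups.

Step 15
Reactants: 20 hexaol
Product: 21 target diacetate
Conditions: Ac2O (2.2 equiv), pyridine, −20 to 0 °C
Reagents that add atoms: acetic anhydride, CC(=O)OC(C)=O
Why: Rate-controlled acylation should take the two equivalent primary hydroxyls well before the hindered secondary C6 hydroxyl and the three tertiary hydroxyls.

Compound list
1 | furan-2-ylmethanol | OCc1ccco1 | starting material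
2 | 6-hydroxy-2H-pyran-3(6H)-one (racemic) | O=C1COC(O)C=C1 | intermediate
3 | 6-acetoxy-2H-pyran-3(6H)-one (racemic) | O=C1COC(OC(C)=O)C=C1 | intermediate
4 | (R)-4-(tert-butyldimethylsilyloxy)cyclopent-2-en-1-one | O=C1C=C[C@H](O[Si](C)(C)C(C)(C)C)C1 | starting material
5 | 3-oxidopyrylium (not isolated) | [O-]c1ccc[o+]c1 | intermediate
6 | 6,10-epoxy-bridged cis-bicyclo[5.3.0]dec-8-ene-2,7-dione, 4α-OTBS, H1/H5 α, exo/endo mixture at C6/C10 | O=C1C[C@@H](O[Si](C)(C)C(C)(C)C)[C@H]2[C@@H]1C3C=CC(=O)C2O3 | intermediate
7 | 8,9-dihydro derivative of 6 | O=C1C[C@@H](O[Si](C)(C)C(C)(C)C)[C@H]2[C@@H]1C3CCC(=O)C2O3 | intermediate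
8 | bis-hydrazone of 7 (not isolated) | NN=C1C[C@@H](O[Si](C)(C)C(C)(C)C)[C@H]2[C@@H]1C3CCC(=NN)C2O3 | intermediate
9 | 4α-(tert-butyldimethylsilyloxy)-cis-bicyclo[5.3.0]dec-6-en-10-ol, H1/H5 α, C10 epimers | CC(C)(C)[Si](C)(C)O[C@@H]1CC[C@@H]2[C@H]1C=CCCC2O | intermediate
10 | cis-bicyclo[5.3.0]dec-6-ene-4α,10-diol, H1/H5 α, C10 epimers | O[C@@H]1CC[C@@H]2[C@H]1C=CCCC2O | intermediate
11 | cis-bicyclo[5.3.0]dec-6-ene-4,10-dione, H1/H5 α | O=C1CC[C@@H]2[C@H]1C=CCCC2=O | intermediate
12 | 4,10-dimethylidene-cis-bicyclo[5.3.0]dec-6-ene, H1/H5 α | C=C1CC[C@@H]2[C@H]1C=CCCC2=C | intermediate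
13 | 4β,10β-dimethyl-cis-bicyclo[5.3.0]dec-6-ene-4α,10α-diol | C[C@@]1(O)CC[C@@H]2[C@H]1C=CCC[C@@]2(C)O | intermediate
14 | 6α,7α-epoxy-4β,10β-dimethyl-cis-bicyclo[5.3.0]decane-4α,10α-diol | C[C@@]1(O)CC[C@@H]2[C@H]1[C@H]3O[C@H]3CC[C@@]2(C)O | intermediate
15 | 2-bromoprop-2-en-1-ol | OCC(Br)=C | starting material
16 | (2-bromoallyloxy)(tert-butyl)dimethylsilane | C=C(Br)CO[Si](C)(C)C(C)(C)C | intermediate
17 | [3-(tert-butyldimethylsilyloxy)prop-1-en-2-yl]lithium (not isolated) | [Li]C(=C)CO[Si](C)(C)C(C)(C)C | intermediate
18 | 7β-[3-(tert-butyldimethylsilyloxy)prop-1-en-2-yl]-4β,10β-dimethyl-cis-bicyclo[5.3.0]decane-4α,6α,10α-triol | C[C@@]1(O)CC[C@@H]2[C@H]1[C@@H](O)[C@H](C(=C)CO[Si](C)(C)C(C)(C)C)CC[C@@]2(C)O | intermediate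
19 | 7β-(3-hydroxyprop-1-en-2-yl)-4β,10β-dimethyl-cis-bicyclo[5.3.0]decane-4α,6α,10α-triol | C[C@@]1(O)CC[C@@H]2[C@H]1[C@@H](O)[C@H](C(=C)CO)CC[C@@]2(C)O | intermediate
20 | 2-(4α,6α,10α-trihydroxy-4β,10β-dimethyl-cis-bicyclo[5.3.0]decan-7β-yl)propane-1,2,3-triol | C[C@@]1(O)CC[C@@H]2[C@H]1[C@@H](O)[C@H](C(O)(CO)CO)CC[C@@]2(C)O | intermediate
21 | target: 12,13-diacetate of the 4α,6α,10α,11,12,13-hexaol (1αH,5αH-guaiane skeleton) | CC(=O)OCC(O)(COC(C)=O)[C@@H]1CC[C@@](C)(O)[C@@H]2CC[C@@](C)(O)[C@@H]2[C@H]1O | target

Total step count: 15. Longest linear sequence: 14 steps (steps 1–10 and 12–15; step 11 is a one-step branch).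

Steps most likely to fail

Step 3 (key step). The process at risk is dimerisation of ylide 5 outrunning its addition to the β-substituted, only moderately electron-poor enone, together with erosion of regiocontrol. The fallback activates the two-carbon partner tracelessly. Setting out from 4, α-iodination (I2, pyridine, CH2Cl2) gives (R)-2-iodo-4-(tert-butyldimethylsilyloxy)cyclopent-2-en-1-one F1, a more electron-poor dipolarophile. Cycloaddition with 5 (from 3 and iPr2NEt) gives the 1-iodo cycloadduct F2. Hydrogenation over Pd/C with Et3N then saturates C8=C9 and hydrogenolyses the C–I bond, coming back to the route at 7.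

Step 5. The process at risk is β-elimination of the silyloxy group, or epimerisation at C1 next to the C2 hydrazone, in the strongly basic second stage. The fallback separates the two events and avoids strong base. Setting out from 7, hydrazine hydrate with AcOH in MeOH at 0–25 °C forms 8 and carries out only the eliminative bridge opening, leaving the cyclopentanone as the ring-opened C2 hydrazone F3. Exchange with aqueous acetone/AcOH frees the ring-opened C2 ketone F4. TsNHNH2 in EtOH gives the tosylhydrazone F5, and catecholborane followed by NaOAc·3H2O in CHCl3 reduces it to the methylene, coming back to the route at 9.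

Step 9. The process at risk is poor facial selectivity when the two tertiary radicals are captured by oxygen. The fallback replaces the radical hydration by an ionic one. Setting out from 12, Hg(OAc)2 in THF/H2O adds to the two 1,1-disubstituted alkenes in preference to C6=C7 and gives the bis(acetoxymercurio) diol F6, water attacking the mercurinium ions at C4 and C10 from the convex face. Demercuration with NaBH4/NaOH comes back to the route at 13.

Further compounds
F1 | step 3 | (R)-2-iodo-4-(tert-butyldimethylsilyloxy)cyclopent-2-en-1-one | O=C1C(I)=C[C@H](O[Si](C)(C)C(C)(C)C)C1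
F2 | step 3 | 1-iodo analogue of cycloadduct 6 (exo/endo mixture at C6/C10) | O=C1C[C@@H](O[Si](C)(C)C(C)(C)C)[C@H]2[C@]1(I)C3C=CC(=O)C2O3
F3 | step 5 | C2 hydrazone of 4α-(tert-butyldimethylsilyloxy)-10-hydroxy-cis-bicyclo[5.3.0]dec-6-en-2-one | NN=C1C[C@@H](O[Si](C)(C)C(C)(C)C)[C@H]2[C@@H]1C(O)CCC=C2
F4 | step 5 | 4α-(tert-butyldimethylsilyloxy)-10-hydroxy-cis-bicyclo[5.3.0]dec-6-en-2-one | O=C1C[C@@H](O[Si](C)(C)C(C)(C)C)[C@H]2[C@@H]1C(O)CCC=C2
F5 | step 5 | tosylhydrazone of F4 | Cc1ccc(cc1)S(=O)(=O)NN=C1C[C@@H](O[Si](C)(C)C(C)(C)C)[C@H]2[C@@H]1C(O)CCC=C2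
F6 | step 9 | 4β,10β-bis(acetoxymercuriomethyl)-cis-bicyclo[5.3.0]dec-6-ene-4α,10α-diol | CC(=O)O[Hg]C[C@@]1(O)CC[C@@H]2[C@H]1C=CCC[C@@]2(C[Hg]OC(C)=O)O
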